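**Retrosynthetic overview**

1. Target 26 ⇐ silyl ether 25 ⇐ macrocyclic sulfone 24 (reductive removal of PhSO2 from C13). The 14-membered carbocycle is the only ring of the target and is closed once, in step 15.
2. Key disconnection C13–C14: in acyclic 22 the sulfonyl-stabilised C13 carbanion opens an oxirane at its CH2 carbon C14. This closes the macrocycle and releases the C1 tertiary alcohol in the same event. The oxirane is a temporary strained ring, built twice on the same carbinol carbon (steps 5 and 14) and opened twice (steps 7 and 15).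
3. Enabling feature of 22: the three-membered ring O–C1–C14, where C1 is fully substituted and already (R)-configured and C14 is an unhindered CH2, together with the C13 methylene lying between the sulfonyl sulfur and the C11=C12 π-bond. Ring strain at C14 and double stabilisation at C13 make the 14-exo-tet closure feasible.
4. 22 ⇐ alkyne 11 + allylic chloride 17: carboalumination and palladium-catalysed allylation form C5–C6, the (4E)-alkene with its methyl group, and the skipped 4,7-diene. Chloride 17 (C6–C13, 7Z and 11E) comes from neryl acetate.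
5. 11 ⇐ (R)-citronellal: α-methylenation, early allylic oxidation of the side-chain terminus, Sharpless epoxidation (sets C1), and propargyl opening of the oxirane (C2–C3).

Key step: step 15

Remark on locants: the target is named (1R,4E,7Z,11E)-1-[(2R,5E)-7-hydroxy-6-methylhept-5-en-2-yl]-4,8,12-trimethylcyclotetradeca-4,7,11-trien-1-ol, and its ring locants C1–C14 are used for the corresponding atoms of all open-chain intermediates. TBS = tert-butyl(dimethyl)silyl, TBDPS = tert-butyl(diphenyl)silyl.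

Assumption: the titanium tartrate epoxidation of the 2-substituted allylic alcohol 5 is reagent-controlled in the usual sense, so that D-(−)-diethyl tartrate gives the (2R)-oxirane (the sense in which it converts 2-methylprop-2-en-1-ol into (R)-2-methylglycidol).

**Route**

Step 1
Reactants: 1 (R)-citronellal
Product: 2 (3R)-3,7-dimethyl-2-methylideneoct-6-enal
Conditions: 37% aq. CH2O, pyrrolidine (10 mol %), EtCO2H (10 mol %), i-PrOH, 45 °C
Reagents that add atoms: formaldehyde C=O
Why: Organocatalytic Mannich condensation–elimination (α-methylenation through the enamine and the formaldehyde-derived iminium ion) installs the methylene carbon that becomes C2, and the stereocentre is not α to the carbonyl and is not touched.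

Step 2
Reactants: 2 (3R)-3,7-dimethyl-2-methylideneoct-6-enal
Product: 3 (3R,6E)-8-hydroxy-3,7-dimethyl-2-methylideneoct-6-enal
Conditions: SeO2 (0.3 equiv), t-BuOOH (70% aq.), salicylic acid (cat.), CH2Cl2, 0 °C → rt
Reagents that add atoms: selenium dioxide O=[Se]=O; tert-butyl hydroperoxide CC(C)(C)OO
Why: SeO2 allylic oxidation (ene reaction followed by [2,3]-sigmatropic shift) should attack only the electron-rich trisubstituted alkene at its (E)-methyl group and give the (E)-allylic alcohol, because the enal alkene is electron-poor and the aldehyde has no α-hydrogen.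

Step 3
Reactants: 3 (3R,6E)-8-hydroxy-3,7-dimethyl-2-methylideneoct-6-enal
Product: 4 (3R,6E)-8-(TBDPS-oxy)-3,7-dimethyl-2-methylideneoct-6-enal
Conditions: TBDPSCl, imidazole, CH2Cl2, 0 °C → rt
Reagents that add atoms: tert-butyl(chloro)diphenylsilane CC(C)(C)[Si](Cl)(c1ccccc1)c1ccccc1
Why: Standard silylation of a primary allylic alcohol; the bulky silyl ether is chosen because it should outlast the later selective TBS cleavage and all basic and organometallic steps.

Step 4
Reactants: 4 (3R,6E)-8-(TBDPS-oxy)-3,7-dimethyl-2-methylideneoct-6-enal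
Product: 5 (3R,6E)-8-(TBDPS-oxy)-3,7-dimethyl-2-methylideneoct-6-en-1-ol
Conditions: NaBH4, CeCl3·7H2O, MeOH, −20 °C
Reagents that add atoms: none
Why: Luche reduction, in which CeCl3 steers hydride to the carbonyl carbon and so avoids conjugate reduction of the α-methylene aldehyde.

Step 5
Reactants: 5 (3R,6E)-8-(TBDPS-oxy)-3,7-dimethyl-2-methylideneoct-6-en-1-ol
Product: 6 [(2R)-2-[(2R,5E)-7-(TBDPS-oxy)-6-methylhept-5-en-2-yl]oxiran-2-yl]methanol
Conditions: Ti(OiPr)4 (10 mol %), D-(−)-diethyl tartrate (12 mol %), t-BuOOH (decane), 4 Å MS, CH2Cl2, −20 °C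
Reagents that add atoms: tert-butyl hydroperoxide CC(C)(C)OO
Why: Sharpless asymmetric epoxidation of the only free allylic alcohol sets the future C1 stereocentre under reagent control by the titanium D-(−)-tartrate complex, which should override the small bias of the neighbouring C–H stereocentre, and the silylated trisubstituted alkene is not a substrate.

Step 6
Reactants: 6 [(2R)-2-[(2R,5E)-7-(TBDPS-oxy)-6-methylhept-5-en-2-yl]oxiran-2-yl]methanol
Product: 7 tert-butyl({(2S)-2-[(2R,5E)-7-(TBDPS-oxy)-6-methylhept-5-en-2-yl]oxiran-2-yl}methoxy)dimethylsilane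
Conditions: TBSCl, imidazole, CH2Cl2, 0 °C → rt
Reagents that add atoms: tert-butyl(chloro)dimethylsilane CC(C)(C)[Si](C)(C)Cl
Why: Silylation under weakly basic conditions blocks the primary hydroxyl (the descriptor changes by priority only).

Step 7
Reactants: 7 tert-butyl({(2S)-2-[(2R,5E)-7-(TBDPS-oxy)-6-methylhept-5-en-2-yl]oxiran-2-yl}methoxy)dimethylsilane; 8 1-(trimethylsilyl)propyne
Product: 11 (2R)-1-(TBS-oxy)-2-[(2R,5E)-7-(TBDPS-oxy)-6-methylhept-5-en-2-yl]hex-5-yn-2-ol, via 3-lithio-1-(trimethylsilyl)propyne 9 (not isolated), via 6-(trimethylsilyl) alkynol 10 (not isolated)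
Conditions: 8, n-BuLi, TMEDA, Et2O, 0 °C; then 7, 0 °C → rt; aq. NH4Cl; then K2CO3 (cat.), MeOH, rt
Reagents that add atoms: none
Why: SN2 opening of the 2,2-disubstituted oxirane at its CH2 carbon by the propargylic lithium reagent forms the C2–C3 bond without touching the C1–O bond, so the configuration is kept, and carbonate methanolysis then cleaves only the alkynyl C–Si bond.

Step 8
Reactants: 12 neryl acetate
Product: 13 (2Z,6E)-8-hydroxy-3,7-dimethylocta-2,6-dien-1-yl acetate
Conditions: SeO2 (cat.), t-BuOOH, salicylic acid (cat.), CH2Cl2, rt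
Reagents that add atoms: selenium dioxide O=[Se]=O; tert-butyl hydroperoxide CC(C)(C)OO
Why: SeO2 allylic oxidation at the (E)-methyl group of the terminal trisubstituted alkene, the 2,3-alkene being deactivated by the allylic acetate, should give the (6E)-alcohol that later becomes C13.

Step 9
Reactants: 13 (2Z,6E)-8-hydroxy-3,7-dimethylocta-2,6-dien-1-yl acetate
Product: 15 (2Z,6E)-3,7-dimethyl-8-(phenylsulfonyl)octa-2,6-dien-1-yl acetate, via allylic bromide 14 (not isolated)
Conditions: CBr4, PPh3, CH2Cl2, 0 °C; then PhSO2Na, DMF, rt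
Reagents that add atoms: sodium benzenesulfinate [Na+].[O-]S(=O)c1ccccc1
Why: Appel bromination followed by S-alkylation of the sulfinate, both SN2 at a primary allylic carbon, should retain the alkene position and geometry.

Step 10
Reactants: 15 (2Z,6E)-3,7-dimethyl-8-(phenylsulfonyl)octa-2,6-dien-1-yl acetate
Product: 16 (2Z,6E)-3,7-dimethyl-8-(phenylsulfonyl)octa-2,6-dien-1-ol
Conditions: K2CO3 (cat.), MeOH, rt
Reagents that add atoms: none
Why: Base-catalysed transesterification removes the acetate under conditions too mild to isomerise the allylic sulfone.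

Step 11
Reactants: 16 (2Z,6E)-3,7-dimethyl-8-(phenylsulfonyl)octa-2,6-dien-1-ol
Product: 17 {[(2E,6Z)-8-chloro-2,6-dimethylocta-2,6-dien-1-yl]sulfonyl}benzene
Conditions: NCS, Me2S, CH2Cl2, −30 °C → 0 °C
Reagents that add atoms: N-chlorosuccinimide O=C1CCC(=O)N1Cl
Why: Corey–Kim chlorination (chloride displaces the alkoxysulfonium group at the primary carbon) should give the allylic chloride without allylic transposition or loss of the Z geometry.

Step 12
Reactants: 11 (2R)-1-(TBS-oxy)-2-[(2R,5E)-7-(TBDPS-oxy)-6-methylhept-5-en-2-yl]hex-5-yn-2-ol; 17 {[(2E,6Z)-8-chloro-2,6-dimethylocta-2,6-dien-1-yl]sulfonyl}benzene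
Product: 19 (2R,5E,8Z,12E)-1-(TBS-oxy)-2-[(2R,5E)-7-(TBDPS-oxy)-6-methylhept-5-en-2-yl]-5,9,13-trimethyl-14-(phenylsulfonyl)tetradeca-5,8,12-trien-2-ol, via alkenyl(dimethyl)alane 18 (not isolated)
Conditions: AlMe3 (3 equiv), Cp2ZrCl2 (25 mol %), ClCH2CH2Cl, rt; then 17, Pd(PPh3)4 (5 mol %), THF, rt
Reagents that add atoms: trimethylaluminium C[Al](C)C
Why: Negishi zirconium-catalysed syn-carboalumination (methyl to the internal carbon, aluminium to the terminus) sets the (4E)-alkene with the C4 methyl group, and the alkenylalane should then couple with the allylic chloride under zerovalent palladium catalysis at the primary terminus with retention of both alkene geometries, forming C5–C6 and the skipped diene.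

Step 13
Reactants: 19 (2R,5E,8Z,12E)-1-(TBS-oxy)-2-[(2R,5E)-7-(TBDPS-oxy)-6-methylhept-5-en-2-yl]-5,9,13-trimethyl-14-(phenylsulfonyl)tetradeca-5,8,12-trien-2-ol
Product: 20 (2R,5E,8Z,12E)-2-[(2R,5E)-7-(TBDPS-oxy)-6-methylhept-5-en-2-yl]-5,9,13-trimethyl-14-(phenylsulfonyl)tetradeca-5,8,12-triene-1,2-diol
Conditions: HF·pyridine, pyridine, THF, 0 °C
Reagents that add atoms: none
Why: Buffered fluoride cleavage should remove the primary TBS ether selectively, the much bulkier TBDPS ether being far slower to react.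

Step 14
Reactants: 20 (2R,5E,8Z,12E)-2-[(2R,5E)-7-(TBDPS-oxy)-6-methylhept-5-en-2-yl]-5,9,13-trimethyl-14-(phenylsulfonyl)tetradeca-5,8,12-triene-1,2-diol
Product: 22 (2R)-2-[(2R,5E)-7-(TBDPS-oxy)-6-methylhept-5-en-2-yl]-2-[(3E,6Z,10E)-3,7,11-trimethyl-12-(phenylsulfonyl)dodeca-3,6,10-trien-1-yl]oxirane, via primary tosylate 21 (not isolated)
Conditions: TsCl, Et3N, Bu2SnO (2 mol %), CH2Cl2, rt; then K2CO3, MeOH, rt
Reagents that add atoms: none
Why: Tin-acetal-catalysed sulfonylation selects the primary hydroxyl of the 1,2-diol and intramolecular Williamson closure (3-exo-tet) by the tertiary oxygen gives the oxirane with the C1–O bond untouched, so C1 keeps its configuration while the base is too weak to engage the sulfone.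

Step 15
Reactants: 22 (2R)-2-[(2R,5E)-7-(TBDPS-oxy)-6-methylhept-5-en-2-yl]-2-[(3E,6Z,10E)-3,7,11-trimethyl-12-(phenylsulfonyl)dodeca-3,6,10-trien-1-yl]oxirane
Product: 24 (1S,4E,7Z,11E)-1-[(2R,5E)-7-(TBDPS-oxy)-6-methylhept-5-en-2-yl]-4,8,12-trimethyl-13-(phenylsulfonyl)cyclotetradeca-4,7,11-trien-1-ol as a mixture of C13 epimers, via C13-lithio sulfone 23 (not isolated)
Conditions: LiN(SiMe3)2 (2 equiv), THF–DMPU, 0.002 M, −78 °C → 45 °C; aq. NH4Cl
Reagents that add atoms: none
Why: The amide base removes a proton from C13, which is acidified jointly by the phenylsulfonyl group and the C11=C12 π-bond, and the α-sulfonyl allyllithium 23 attacks the oxirane CH2 (C14) from the backside in an SN2 step driven by release of the oxirane strain (about 27 kcal/mol), giving the lithium alkoxide of the C1 carbinol. The closest known reaction type is the intramolecular opening of epoxides by sulfur-stabilised allylic carbanions, which has been used to close 14-membered terpenoid carbocycles. The single ring formed is closed in a 14-exo-tet mode, the C14–O bond that breaks lying outside the new carbocycle. C1 is not a new stereocentre, since its C–O bond is not touched and the (R) arrangement set in step 5 is carried into the ring (the descriptor reads S only because the sulfonyl group changes priorities), while the new centre C13 forms without control and is erased in step 16. The step needs regioselectivity at both partners and ring closure over oligomerisation: the fully substituted C1 blocks attack at the other oxirane carbon, the sulfonyl group localises bond formation at the α-carbon C13 rather than at C11, the bis-allylic C6 methylene (pKa about 35) is not deprotonated by a base that suffices for the sulfone (pKa about 23), and high dilution disfavours intermolecular opening.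

Step 16
Reactants: 24 (1S,4E,7Z,11E)-1-[(2R,5E)-7-(TBDPS-oxy)-6-methylhept-5-en-2-yl]-4,8,12-trimethyl-13-(phenylsulfonyl)cyclotetradeca-4,7,11-trien-1-ol
Product: 25 (1R,4E,7Z,11E)-1-[(2R,5E)-7-(TBDPS-oxy)-6-methylhept-5-en-2-yl]-4,8,12-trimethylcyclotetradeca-4,7,11-trien-1-ol
Conditions: PdCl2(dppp) (5 mol %), LiBHEt3, THF, 0 °C
Reagents that add atoms: none
Why: Palladium-catalysed reductive desulfonylation of an allylic sulfone (ionisation by zerovalent palladium, then hydride delivery from the borohydride to the carbon that carried sulfur) should remove the sulfonyl group while leaving the C11=C12 double bond in place and (E)-configured.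

Step 17
Reactants: 25 (1R,4E,7Z,11E)-1-[(2R,5E)-7-(TBDPS-oxy)-6-methylhept-5-en-2-yl]-4,8,12-trimethylcyclotetradeca-4,7,11-trien-1-ol
Product: 26 (1R,4E,7Z,11E)-1-[(2R,5E)-7-hydroxy-6-methylhept-5-en-2-yl]-4,8,12-trimethylcyclotetradeca-4,7,11-trien-1-ol
Conditions: Bu4NF, THF, rt
Reagents that add atoms: none
Why: Fluoride-mediated desilylation frees the primary allylic alcohol under conditions that leave the tertiary alcohol, the skipped diene and all stereocentres untouched.

**Compound list**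

1 | (R)-citronellal, (3R)-3,7-dimethyloct-6-enal | O=CC[C@H](C)CCC=C(C)C | starting material
2 | (3R)-3,7-dimethyl-2-methylideneoct-6-enal | O=CC(=C)[C@H](C)CCC=C(C)C | intermediate
3 | (3R,6E)-8-hydroxy-3,7-dimethyl-2-methylideneoct-6-enal | O=CC(=C)[C@H](C)CC/C=C(\C)CO | intermediate
4 | (3R,6E)-8-(TBDPS-oxy)-3,7-dimethyl-2-methylideneoct-6-enal | O=CC(=C)[C@H](C)CC/C=C(\C)CO[Si](c1ccccc1)(c1ccccc1)C(C)(C)C | intermediate
5 | (3R,6E)-8-(TBDPS-oxy)-3,7-dimethyl-2-methylideneoct-6-en-1-ol | OCC(=C)[C@H](C)CC/C=C(\C)CO[Si](c1ccccc1)(c1ccccc1)C(C)(C)C | intermediate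
6 | [(2R)-2-[(2R,5E)-7-(TBDPS-oxy)-6-methylhept-5-en-2-yl]oxiran-2-yl]methanol | C1O[C@]1([C@H](C)CC/C=C(\C)CO[Si](c2ccccc2)(c2ccccc2)C(C)(C)C)CO | intermediate
7 | tert-butyl({(2S)-2-[(2R,5E)-7-(TBDPS-oxy)-6-methylhept-5-en-2-yl]oxiran-2-yl}methoxy)dimethylsilane (TBS ether of 6, same spatial arrangement) | C1O[C@]1([C@H](C)CC/C=C(\C)CO[Si](c2ccccc2)(c2ccccc2)C(C)(C)C)CO[Si](C)(C)C(C)(C)C | intermediate
8 | 1-(trimethylsilyl)propyne | CC#C[Si](C)(C)C | starting material
9 | 3-lithio-1-(trimethylsilyl)propyne | [Li]CC#C[Si](C)(C)C | intermediate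
10 | (2R)-1-(TBS-oxy)-2-[(2R,5E)-7-(TBDPS-oxy)-6-methylhept-5-en-2-yl]-6-(trimethylsilyl)hex-5-yn-2-ol | C[Si](C)(C)C#CCC[C@@](O)([C@H](C)CC/C=C(\C)CO[Si](c1ccccc1)(c1ccccc1)C(C)(C)C)CO[Si](C)(C)C(C)(C)C | intermediate
11 | (2R)-1-(TBS-oxy)-2-[(2R,5E)-7-(TBDPS-oxy)-6-methylhept-5-en-2-yl]hex-5-yn-2-ol | C#CCC[C@@](O)([C@H](C)CC/C=C(\C)CO[Si](c1ccccc1)(c1ccccc1)C(C)(C)C)CO[Si](C)(C)C(C)(C)C | intermediate
12 | neryl acetate, (2Z)-3,7-dimethylocta-2,6-dien-1-yl acetate | CC(C)=CCC/C(C)=C\COC(C)=O | starting material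
13 | (2Z,6E)-8-hydroxy-3,7-dimethylocta-2,6-dien-1-yl acetate | OC/C(C)=C/CC/C(C)=C\COC(C)=O | intermediate
14 | (2Z,6E)-8-bromo-3,7-dimethylocta-2,6-dien-1-yl acetate | BrC/C(C)=C/CC/C(C)=C\COC(C)=O | intermediate
15 | (2Z,6E)-3,7-dimethyl-8-(phenylsulfonyl)octa-2,6-dien-1-yl acetate | O=S(=O)(c1ccccc1)C/C(C)=C/CC/C(C)=C\COC(C)=O | intermediate
16 | (2Z,6E)-3,7-dimethyl-8-(phenylsulfonyl)octa-2,6-dien-1-ol | O=S(=O)(c1ccccc1)C/C(C)=C/CC/C(C)=C\CO | intermediate
17 | {[(2E,6Z)-8-chloro-2,6-dimethylocta-2,6-dien-1-yl]sulfonyl}benzene | O=S(=O)(c1ccccc1)C/C(C)=C/CC/C(C)=C\CCl | intermediate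
18 | (E)-alkenyl(dimethyl)alane from 11: Me2Al on C5, new methyl on C4, tertiary oxygen as its dimethylaluminium alkoxide | C[Al](C)/C=C(\C)CC[C@@](O[Al](C)C)([C@H](C)CC/C=C(\C)CO[Si](c1ccccc1)(c1ccccc1)C(C)(C)C)CO[Si](C)(C)C(C)(C)C | intermediate
19 | (2R,5E,8Z,12E)-1-(TBS-oxy)-2-[(2R,5E)-7-(TBDPS-oxy)-6-methylhept-5-en-2-yl]-5,9,13-trimethyl-14-(phenylsulfonyl)tetradeca-5,8,12-trien-2-ol | O=S(=O)(c1ccccc1)C/C(C)=C/CC/C(C)=C\C/C=C(\C)CC[C@@](O)([C@H](C)CC/C=C(\C)CO[Si](c1ccccc1)(c1ccccc1)C(C)(C)C)CO[Si](C)(C)C(C)(C)C | intermediate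
20 | (2R,5E,8Z,12E)-2-[(2R,5E)-7-(TBDPS-oxy)-6-methylhept-5-en-2-yl]-5,9,13-trimethyl-14-(phenylsulfonyl)tetradeca-5,8,12-triene-1,2-diol | O=S(=O)(c1ccccc1)C/C(C)=C/CC/C(C)=C\C/C=C(\C)CC[C@@](O)([C@H](C)CC/C=C(\C)CO[Si](c1ccccc1)(c1ccccc1)C(C)(C)C)CO | intermediate
21 | 1-(4-methylbenzenesulfonate) of diol 20 | O=S(=O)(c1ccccc1)C/C(C)=C/CC/C(C)=C\C/C=C(\C)CC[C@@](O)([C@H](C)CC/C=C(\C)CO[Si](c1ccccc1)(c1ccccc1)C(C)(C)C)COS(=O)(=O)c1ccc(C)cc1 | intermediate
22 | (2R)-2-[(2R,5E)-7-(TBDPS-oxy)-6-methylhept-5-en-2-yl]-2-[(3E,6Z,10E)-3,7,11-trimethyl-12-(phenylsulfonyl)dodeca-3,6,10-trien-1-yl]oxirane | O=S(=O)(c1ccccc1)C/C(C)=C/CC/C(C)=C\C/C=C(\C)CC[C@@]1([C@H](C)CC/C=C(\C)CO[Si](c2ccccc2)(c2ccccc2)C(C)(C)C)CO1 | intermediate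
23 | C13-lithio derivative of 22 (lithium on the sulfonyl-bearing carbon) | [Li]C(S(=O)(=O)c1ccccc1)/C(C)=C/CC/C(C)=C\C/C=C(\C)CC[C@@]1([C@H](C)CC/C=C(\C)CO[Si](c2ccccc2)(c2ccccc2)C(C)(C)C)CO1 | intermediate
24 | (1S,4E,7Z,11E)-1-[(2R,5E)-7-(TBDPS-oxy)-6-methylhept-5-en-2-yl]-4,8,12-trimethyl-13-(phenylsulfonyl)cyclotetradeca-4,7,11-trien-1-ol, C13 epimers (C1 spatially as in 26) | C/C1=C/C/C=C(\C)CC[C@@](O)([C@H](C)CC/C=C(\C)CO[Si](c2ccccc2)(c2ccccc2)C(C)(C)C)CC(S(=O)(=O)c2ccccc2)/C(C)=C/CC1 | intermediate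
25 | (1R,4E,7Z,11E)-1-[(2R,5E)-7-(TBDPS-oxy)-6-methylhept-5-en-2-yl]-4,8,12-trimethylcyclotetradeca-4,7,11-trien-1-ol | C/C1=C/C/C=C(\C)CC[C@@](O)([C@H](C)CC/C=C(\C)CO[Si](c2ccccc2)(c2ccccc2)C(C)(C)C)CC/C(C)=C/CC1 | intermediate
26 | (1R,4E,7Z,11E)-1-[(2R,5E)-7-hydroxy-6-methylhept-5-en-2-yl]-4,8,12-trimethylcyclotetradeca-4,7,11-trien-1-ol | C/C1=C/C/C=C(\C)CC[C@@](O)([C@H](C)CC/C=C(\C)CO)CC/C(C)=C/CC1 | target

**Step count and risks**

Total step count: 17. Longest linear sequence: 13 steps (steps 1–7 and 12–17); chloride 17 is made in 4 steps (8–11).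

Steps most likely to fail:

1. Step 15. The opening of the hindered oxirane may be slow enough for intermolecular oligomerisation or base-induced isomerisation of the oxirane to an allylic alcohol to compete with ring closure. The fallback sets out from 20 and returns at 25, forming the same C13–C14 bond by carbonyl addition. Parikh–Doering oxidation of the primary hydroxyl of 20 (SO3·pyridine, DMSO, i-Pr2NEt) gives the α-hydroxy aldehyde F1. LiN(SiMe3)2 (2.2 equiv) in THF at −78 °C under high dilution then adds the C13 sulfonyl carbanion to the C14 aldehyde, a much faster process than epoxide opening, to give the macrocyclic β-hydroxy sulfone F2. Acetylation of the secondary hydroxyl (Ac2O, DMAP, pyridine) gives the β-acetoxy sulfone F3, and Julia reductive elimination (Na(Hg), Na2HPO4, MeOH–THF, −20 °C) gives the 11,13-diene F4. Diimide (2-nitrobenzenesulfonyl hydrazide, Et3N, CH2Cl2) should saturate only the disubstituted C13=C14 bond and give 25, which also bypasses step 16.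

2. Step 16. Hydride may be delivered at C11 instead of C13, moving the double bond to C12=C13, or the (11E) geometry may be lost by isomerisation of the allylpalladium intermediate. The fallback sets out from 24 and returns at 25. A radical chain reaction with Bu3SnH and AIBN (benzene, 80 °C) replaces the sulfonyl group by tin with allylic transposition (the stannyl radical adds at C11 and the sulfonyl radical leaves from C13), giving the allylstannane F5. Protodestannylation with acetic acid (SE2′, proton to C13, tin lost from C11) transposes the double bond back to C11=C12, where the anti pathway should favour the (E)-alkene, and gives 25. The alkene position is then fixed by two consecutive transpositions and not by the site of hydride attack.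

3. Step 12. The Lewis acidic aluminium species may ionise the allylic sulfone of 17, or methyl transfer may compete with alkenyl transfer, during the one-pot coupling. The fallback sets out from alane 18 (made from 11 as in step 12) and returns at 19. The alane is transmetalated with 2-isopropoxy-4,4,5,5-tetramethyl-1,3,2-dioxaborolane and worked up to the isolable (E)-alkenyl pinacol boronate F6. Suzuki–Miyaura coupling of F6 with chloride 17 (PdCl2(dppf), K3PO4, THF–H2O, 40 °C) then forms the C5–C6 bond in the absence of aluminium and gives 19.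

**Further compounds**

F1 | step 15 | (2R,5E,8Z,12E)-2-[(2R,5E)-7-(TBDPS-oxy)-6-methylhept-5-en-2-yl]-2-hydroxy-5,9,13-trimethyl-14-(phenylsulfonyl)tetradeca-5,8,12-trienal | O=S(=O)(c1ccccc1)C/C(C)=C/CC/C(C)=C\C/C=C(\C)CC[C@@](O)([C@H](C)CC/C=C(\C)CO[Si](c1ccccc1)(c1ccccc1)C(C)(C)C)C=O
F2 | step 15 | 14-hydroxy derivative of 24: (4E,7Z,11E)-1-[(2R,5E)-7-(TBDPS-oxy)-6-methylhept-5-en-2-yl]-4,8,12-trimethyl-13-(phenylsulfonyl)cyclotetradeca-4,7,11-triene-1,14-diol, C1 as in 20, C13 and C14 epimers | C/C1=C/C/C=C(\C)CC[C@@](O)([C@H](C)CC/C=C(\C)CO[Si](c2ccccc2)(c2ccccc2)C(C)(C)C)C(O)C(S(=O)(=O)c2ccccc2)/C(C)=C/CC1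
F3 | step 15 | 14-O-acetate of F2 | C/C1=C/C/C=C(\C)CC[C@@](O)([C@H](C)CC/C=C(\C)CO[Si](c2ccccc2)(c2ccccc2)C(C)(C)C)C(OC(C)=O)C(S(=O)(=O)c2ccccc2)/C(C)=C/CC1
F4 | step 15 | (1R,4E,7Z,11E,13E)-1-[(2R,5E)-7-(TBDPS-oxy)-6-methylhept-5-en-2-yl]-4,8,12-trimethylcyclotetradeca-4,7,11,13-tetraen-1-ol | C/C1=C/C/C=C(\C)CC[C@@](O)([C@H](C)CC/C=C(\C)CO[Si](c2ccccc2)(c2ccccc2)C(C)(C)C)/C=C/C(C)=C/CC1
F5 | step 16 | (4E,7Z)-1-[(2R,5E)-7-(TBDPS-oxy)-6-methylhept-5-en-2-yl]-4,8,12-trimethyl-11-(tributylstannyl)cyclotetradeca-4,7,12-trien-1-ol, C1 as in 25, C11 epimers and 12E/Z mixture | C/C1=C/C/C=C(\C)CC[C@@](O)([C@H](C)CC/C=C(\C)CO[Si](c2ccccc2)(c2ccccc2)C(C)(C)C)CC=C(C)C([Sn](CCCC)(CCCC)CCCC)CC1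
F6 | step 12 | (2R,5E)-1-(TBS-oxy)-2-[(2R,5E)-7-(TBDPS-oxy)-6-methylhept-5-en-2-yl]-5-methyl-6-(4,4,5,5-tetramethyl-1,3,2-dioxaborolan-2-yl)hex-5-en-2-ol | CC1(C)OB(/C=C(\C)CC[C@@](O)([C@H](C)CC/C=C(\C)CO[Si](c2ccccc2)(c2ccccc2)C(C)(C)C)CO[Si](C)(C)C(C)(C)C)OC1(C)C
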